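The cyclohexene ring (C1 bearing isopropenyl, C2=C3 with the C3 methyl, C4 bearing CH2OAr, quaternary C5, C6H2) is cut at C3–C4 and C5–C6. The cis carbons on C4 and C5 are read as the carbonyl and acetal carbons of a 5-menthyloxy-4-methylbutenolide. One Diels–Alder reaction with a 2-silyloxypenta-1,3-diene then closes the ring, sets C4 and C5 and leaves a C1 enol ether. The precursor pair is the (5R) acetal and the triisopropylsilyl dienol ether; the bulky silyl group lets the enol ether outlive the chain-building steps, so the C1 enone is unmasked only late.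

Key step: step 4

Remarks and assumptions
- Ring atoms keep the numbering above throughout. "Upper face" is the face that carries CH2OAr, the acid chain and isopropenyl in the target. Ar = 2-oxo-2H-chromen-7-yl; TIPS = triisopropylsilyl.
- Stereochemical bookkeeping: addition anti to the menthyloxy group of the (5R) acetal puts the lactone carbonyl carbon (on C4) and the acetal carbon (on C5) on the upper face and the C5 methyl on the lower face, as in the target. C1 is set in steps 11 and 13.
- Assumption: the (5R) epimer of 6 is the one that crystallises, as is usual for l-menthyl acetals of this lactone family; otherwise the epimers are separated by chromatography and the unwanted one is re-equilibrated with acid.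
- Assumption: 10 is drawn as the endo adduct at C3; either C3 epimer serves, because C3 becomes sp2 in step 10.
- Assumption: a 12 kbar pressure vessel is available.
- Order of events: the enone is formed only after the C4 carbonyl has become CH2OAr (no C4–H flanked by enone and carbonyl), and the acrylate is saturated before the coumarin is attached.

Step 1
Reactants: 1 glyoxylic acid (as monohydrate); 2 propanal
Product: 3 5-hydroxy-4-methylfuran-2(5H)-one (racemic)
Conditions: morpholine·HCl (1 equiv), dioxane/H2O, reflux
Reagents that add atoms: none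
Why: Amine-salt-mediated crossed aldol condensation (propanal α-carbon onto the glyoxylic aldehyde, then dehydration) gives (Z)-3-formylbut-2-enoic acid, which closes to the cyclic pseudo-acid; the lactol carbon is racemic here and is sorted out in step 2.

Step 2
Reactants: 3 5-hydroxy-4-methylfuran-2(5H)-one; 4 l-menthol
Product: 6 (5R)-5-(l-menthyloxy)-4-methylfuran-2(5H)-one, via epimeric acetal mixture 5 (not isolated)
Conditions: p-TsOH·H2O (cat.), toluene, reflux, Dean–Stark; crystallisation from hexane, −20 °C; mother liquor re-equilibrated with p-TsOH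
Reagents that add atoms: none
Why: Acid-catalysed acetalisation of the pseudo-acid with azeotropic removal of water gives both C5 epimers, which interconvert under acid through the ring oxocarbenium ion, so the (5R) epimer should be collected by crystallisation.

Step 3
Reactants: 7 (E)-pent-3-en-2-one
Product: 9 (E)-2-(triisopropylsilyloxy)penta-1,3-diene, via lithium dienolate 8 (not isolated)
Conditions: LiN(iPr)2 (1.05 equiv), THF, −78 °C; TIPSOTf, −78 → 0 °C
Reagents that add atoms: triisopropylsilyl trifluoromethanesulfonate, CC(C)[Si](OS(=O)(=O)C(F)(F)F)(C(C)C)C(C)C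
Why: Kinetic α′-deprotonation of the methyl ketone by the hindered amide and O-silylation of the cross-conjugated lithium dienolate (silyl enol ether formation) give the 2-silyloxydiene with the (E)-alkene untouched.

Step 4
Reactants: 6 (5R)-5-(l-menthyloxy)-4-methylfuran-2(5H)-one; 9 (E)-2-(triisopropylsilyloxy)penta-1,3-diene
Product: 10 (3R,3aR,7S,7aS)-3-(l-menthyloxy)-3a,7-dimethyl-5-(triisopropylsilyloxy)-3a,4,7,7a-tetrahydro-2-benzofuran-1(3H)-one
Conditions: 9 (3 equiv), 2,6-di-tert-butyl-4-methylphenol (cat.), CH2Cl2, 12 kbar, 40 °C, 72 h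
Reagents that add atoms: none
Why: A concerted, asynchronous, normal-demand [4+2] cycloaddition joins the diene CH2 terminus to the butenolide β-carbon (C5–C6) and the methyl-bearing terminus to the α-carbon (C3–C4); pressure exploits the strongly negative activation volume to offset the β-methyl group without a Lewis acid that could ionise the acetal or the enol ether. The closest known reaction type is the Diels–Alder addition of 5-alkoxy-2(5H)-furanones to 2-silyloxydienes. The carbocycle closes by intermolecular suprafacial–suprafacial cycloaddition, both new σ-bonds forming on one face of each partner, so the six-membered ring is cis-fused to the lactone. C4 and C5 are fixed relative to each other by the cis alkene geometry locked in the butenolide and in the absolute sense by the (5R) acetal carbon, whose menthyloxy group shields its own face so that the diene adds anti to it; C3 follows from endo approach of the (E)-diene and is erased in step 10. The step needs regio- and π-facial selectivity: the 2-silyloxy group (largest HOMO coefficient at the CH2 terminus) and the terminal methyl group both send the unsubstituted terminus to the β-carbon, which is also the sterically easier way to make the quaternary centre, and the acetal stereocentre supplies the facial bias.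

Step 5
Reactants: 10 cycloadduct
Product: 12 cis-fused hydroxy lactone (pseudo-acid; anomer mixture), via lithium carboxylate aldehyde 11 (not isolated)
Conditions: LiOH·H2O (1.1 equiv), THF/H2O, 0 °C; then 0.5 M HCl to pH 4, 0 °C
Reagents that add atoms: lithium hydroxide, [Li+].[OH-]
Why: Saponification of the pseudo-ester: hydroxide adds to the lactone carbonyl, ring opening and loss of mentholate from the hemiacetal alkoxide give the carboxylate aldehyde (C4 is safe as a carboxylate α-carbon, C5 has no hydrogen), and mild acidification recloses the hydroxy lactone without harming the TIPS enol ether.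

Step 6
Reactants: 12 hydroxy lactone
Product: 14 (E)-enoate acid, via sodium carboxylate aldehyde 13 (not isolated)
Conditions: (MeO)2P(O)CH2CO2Me (2.5 equiv), NaH (2.5 equiv), THF, 0 → 40 °C; then 0.5 M HCl to pH 4
Reagents that add atoms: trimethyl phosphonoacetate, COC(=O)CP(=O)(OC)OC
Why: Horner–Wadsworth–Emmons olefination: the first equivalent of phosphonate anion deprotonates the pseudo-acid and thereby opens it, the second converts the non-enolisable neopentyl aldehyde into the (E)-enoate, and the carboxylate keeps C4 configurationally safe.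

Step 7
Reactants: 14 (E)-enoate acid
Product: 15 saturated ester acid
Conditions: H2 (1 atm), 5% Pd/C, EtOAc, 25 °C
Reagents that add atoms: none
Why: Heterogeneous catalytic hydrogenation saturates the disubstituted, ester-conjugated alkene much faster than the trisubstituted enol ether shielded by the TIPS group, and creates no stereocentre.

Step 8
Reactants: 15 saturated ester acid
Product: 17 primary alcohol, via acyl imidazolide 16 (not isolated)
Conditions: 1,1′-carbonyldiimidazole (1.3 equiv), THF, 25 °C; then NaBH4 (3 equiv), H2O, 0 °C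
Reagents that add atoms: none
Why: Acyl imidazolide formation followed by borohydride reduction is a chemoselective acid-to-alcohol reduction in which NaBH4 attacks only the activated acyl group, leaving the methyl ester, the enol ether and the C4 configuration unchanged.

Step 9
Reactants: 17 primary alcohol; 18 umbelliferone (7-hydroxy-2H-chromen-2-one)
Product: 19 umbelliferyl ether
Conditions: PPh3, DIAD, THF, 0 → 25 °C
Reagents that add atoms: none
Why: Mitsunobu etherification: the acidic 7-hydroxycoumarin protonates the betaine and its phenoxide displaces the oxyphosphonium ion at the primary CH2 by SN2, so no stereocentre is involved.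

Step 10
Reactants: 19 umbelliferyl ether
Product: 20 enone
Conditions: Pd(OAc)2 (1.2 equiv), DMSO, 60 °C
Reagents that add atoms: none
Why: Saegusa–Ito oxidation: exchange of silicon for divalent palladium gives the palladium enolate bound at C2, and syn β-hydride elimination of the C3 hydrogen on the open lower face gives the C2=C3 enone, removing the C3 stereocentre under neutral conditions that cannot trigger γ-deprotonation and loss of ArO−.

Step 11
Reactants: 20 enone
Product: 21 (R)-allylic alcohol (C1 hydroxyl on the lower face)
Conditions: (S)-1-methyl-3,3-diphenyltetrahydro-1H,3H-pyrrolo[1,2-c][1,3,2]oxazaborole [(S)-Me-CBS] (0.5 equiv), catecholborane (1.5 equiv), toluene, −78 °C; MeOH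
Reagents that add atoms: none
Why: Corey–Bakshi–Shibata reduction: the oxazaborolidine–borane complex binds the ketone with the alkenyl arm as the large substituent and delivers hydride to the upper face, setting C1 as (R) with the hydroxyl on the lower face, an approach that the axial C5 methyl on the lower face should reinforce.

Step 12
Reactants: 21 (R)-allylic alcohol
Product: 22 allylic methyl carbonate
Conditions: ClCO2Me, pyridine, DMAP (cat.), CH2Cl2, 0 °C
Reagents that add atoms: methyl chloroformate, COC(=O)Cl
Why: Acylation at oxygen with the chloroformate (carbonate formation) leaves the C1–O bond and therefore the C1 configuration intact.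

Step 13
Reactants: 22 allylic methyl carbonate
Product: 23 methyl ester of the target
Conditions: isopropenyl-B(pin) (2 equiv), Pd(PPh3)4 (5 mol%), THF, 60 °C
Reagents that add atoms: 2-isopropenyl-4,4,5,5-tetramethyl-1,3,2-dioxaborolane, CC(=C)B1OC(C)(C)C(C)(C)O1
Why: Allylic Suzuki–Miyaura coupling: zerovalent palladium ionises the carbonate with inversion to a π-allyl complex on the upper face, the methoxide freed by decarboxylation activates the boronate for transmetalation, and reductive elimination at the less substituted terminus C1 (C3 would become quaternary) places isopropenyl on the upper face, i.e. overall inversion to C1 (S).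

Step 14
Reactants: 23 methyl ester of the target
Product: 25 target acid CNP0301632.1, via trilithium seco-acid salt 24 (not isolated)
Conditions: LiOH·H2O (4 equiv), THF/H2O, 25 °C, dark; then 1 M HCl to pH 2
Reagents that add atoms: lithium hydroxide, [Li+].[OH-]
Why: Saponification of the methyl ester also opens the coumarin lactone to the (Z)-2-oxidocinnamate, which relactonises spontaneously on acidification because the (Z)-geometry is kept in the dark, and no stereocentre is touched.

Compound list
1 | glyoxylic acid (used as monohydrate) | O=CC(=O)O | starting material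
2 | propanal | CCC=O | starting material
3 | 5-hydroxy-4-methylfuran-2(5H)-one (racemic) | OC1OC(=O)C=C1C | intermediate
4 | l-menthol, (1R,2S,5R)-2-isopropyl-5-methylcyclohexan-1-ol | C[C@@H]1CC[C@H]([C@@H](C1)O)C(C)C | starting material
5 | 5-(l-menthyloxy)-4-methylfuran-2(5H)-one, mixture of C5 epimers | C[C@@H]1CC[C@H]([C@@H](C1)OC1OC(=O)C=C1C)C(C)C | intermediate (not isolated)
6 | (5R)-5-(l-menthyloxy)-4-methylfuran-2(5H)-one | C[C@@H]1CC[C@H]([C@@H](C1)O[C@@H]1OC(=O)C=C1C)C(C)C | intermediate (dienophile)
7 | (E)-pent-3-en-2-one | C/C=C/C(C)=O | starting material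
8 | lithium (E)-penta-1,3-dien-2-olate | [Li+].C=C([O-])/C=C/C | intermediate (not isolated)
9 | (E)-2-(triisopropylsilyloxy)penta-1,3-diene | C=C(O[Si](C(C)C)(C(C)C)C(C)C)/C=C/C | intermediate (diene)
10 | (3R,3aR,7S,7aS)-3-(l-menthyloxy)-3a,7-dimethyl-5-(triisopropylsilyloxy)-3a,4,7,7a-tetrahydro-2-benzofuran-1(3H)-one; cis-fused, menthyloxy anti to the carbocycle, C3 methyl (ring numbering) on the upper face | C1C(O[Si](C(C)C)(C(C)C)C(C)C)=C[C@H](C)[C@@H]2C(=O)O[C@@H](O[C@@H]3C[C@H](C)CC[C@H]3C(C)C)[C@]12C | intermediate (key-step product)
11 | lithium salt of the ring-opened aldehyde acid: cyclohexene with C1 OTIPS (C1=C2), C3 methyl, C4 carboxylate, C5 methyl and C5 formyl; carboxylate and formyl cis on the upper face | [Li+].C1C(O[Si](C(C)C)(C(C)C)C(C)C)=C[C@H](C)[C@H](C(=O)[O-])[C@@]1(C=O)C | intermediate (not isolated)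
12 | (3aR,7S,7aS)-3-hydroxy-3a,7-dimethyl-5-(triisopropylsilyloxy)-3a,4,7,7a-tetrahydro-2-benzofuran-1(3H)-one, anomer mixture | C1C(O[Si](C(C)C)(C(C)C)C(C)C)=C[C@H](C)[C@@H]2C(=O)OC(O)[C@]12C | intermediate
13 | sodium salt of the same ring-opened aldehyde acid as 11 | [Na+].C1C(O[Si](C(C)C)(C(C)C)C(C)C)=C[C@H](C)[C@H](C(=O)[O-])[C@@]1(C=O)C | intermediate (not isolated)
14 | (E)-enoate acid: cyclohexene with C1 OTIPS (C1=C2), C3 methyl, C4 CO2H, C5 methyl and C5 (E)-CH=CH–CO2Me; CO2H, C3 methyl and the C5 chain on the upper face | C1C(O[Si](C(C)C)(C(C)C)C(C)C)=C[C@H](C)[C@H](C(=O)O)[C@@]1(/C=C/C(=O)OC)C | intermediate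
15 | saturated ester acid: as 14 with C5 CH2CH2CO2Me | C1C(O[Si](C(C)C)(C(C)C)C(C)C)=C[C@H](C)[C@H](C(=O)O)[C@@]1(CCC(=O)OC)C | intermediate
16 | acyl imidazolide of 15 (C4 C(=O)-imidazol-1-yl) | C1C(O[Si](C(C)C)(C(C)C)C(C)C)=C[C@H](C)[C@H](C(=O)n2ccnc2)[C@@]1(CCC(=O)OC)C | intermediate (not isolated)
17 | primary alcohol: as 15 with C4 CH2OH | C1C(O[Si](C(C)C)(C(C)C)C(C)C)=C[C@H](C)[C@H](CO)[C@@]1(CCC(=O)OC)C | intermediate
18 | umbelliferone, 7-hydroxy-2H-chromen-2-one | O=c1ccc2ccc(O)cc2o1 | starting material
19 | umbelliferyl ether: as 17 with C4 CH2OAr | C1C(O[Si](C(C)C)(C(C)C)C(C)C)=C[C@H](C)[C@H](COc2ccc3ccc(=O)oc3c2)[C@@]1(CCC(=O)OC)C | intermediate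
20 | methyl 3-[(1R,2R)-1,3-dimethyl-5-oxo-2-{[(2-oxo-2H-chromen-7-yl)oxy]methyl}cyclohex-3-en-1-yl]propanoate | O=C1C=C(C)[C@H](COc2ccc3ccc(=O)oc3c2)[C@](C)(CCC(=O)OC)C1 | intermediate
21 | methyl 3-[(1R,2R,5R)-5-hydroxy-1,3-dimethyl-2-{[(2-oxo-2H-chromen-7-yl)oxy]methyl}cyclohex-3-en-1-yl]propanoate (hydroxyl trans to both side chains) | O[C@H]1C=C(C)[C@H](COc2ccc3ccc(=O)oc3c2)[C@](C)(CCC(=O)OC)C1 | intermediate
22 | methyl carbonate of 21 | COC(=O)O[C@H]1C=C(C)[C@H](COc2ccc3ccc(=O)oc3c2)[C@](C)(CCC(=O)OC)C1 | intermediate
23 | methyl 3-[(1R,2R,5S)-1,3-dimethyl-2-{[(2-oxo-2H-chromen-7-yl)oxy]methyl}-5-(prop-1-en-2-yl)cyclohex-3-en-1-yl]propanoate | C=C(C)[C@@H]1C=C(C)[C@H](COc2ccc3ccc(=O)oc3c2)[C@](C)(CCC(=O)OC)C1 | intermediate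
24 | trilithium salt of the seco acid: chain carboxylate, coumarin opened to the (Z)-3-(2-oxidoaryl)acrylate | [Li+].[Li+].[Li+].C=C(C)[C@@H]1C=C(C)[C@H](COc2ccc(/C=C\C(=O)[O-])c([O-])c2)[C@](C)(CCC(=O)[O-])C1 | intermediate (not isolated)
25 | 3-[(1R,2R,5S)-1,3-dimethyl-2-{[(2-oxo-2H-chromen-7-yl)oxy]methyl}-5-(prop-1-en-2-yl)cyclohex-3-en-1-yl]propanoic acid (CNP0301632.1) | C=C(C)[C@@H]1C=C(C)[C@H](COc2ccc3ccc(=O)oc3c2)[C@](C)(CCC(=O)O)C1 | target

Total step count: 14. Longest linear sequence: 13 steps (steps 1, 2 and 4–14); step 3 is a one-step branch.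

Steps most likely to fail

Step 4. The cycloaddition may stall, or the diene may oligomerise before it adds, because bond formation at the methyl-bearing β-carbon is slow. The fallback sets out from 6 and comes back at 10. Addition of Br2 (CH2Cl2, 0 °C) would give the 3,4-dibromo lactone F1, and Et3N in the same flask would eliminate HBr to the 3-bromobutenolide F2, a dienophile with a lower LUMO. Thermal cycloaddition of F2 with 9 (toluene, 90 °C) should proceed with the same orientation and again anti to the menthyloxy group, giving the 7a-bromo cycloadduct F3. Radical debromination (Bu3SnH, azobisisobutyronitrile, toluene, 80 °C), with hydrogen transfer to the convex face of the lactone α-radical, returns to 10.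

Step 13. Ionisation on the hindered upper face may be slow, or the π-allyl intermediate may lose a β-hydrogen to a cyclohexadiene faster than it transmetalates. The fallback sets out from 17 and comes back at 23; it moves the C–C bond formation ahead of the coumarin so that an organocopper reagent can be used. Silylation (t-BuMe2SiCl, imidazole, DMF) gives the silyl ether F4. Saegusa–Ito oxidation as in step 10 gives the enone F5, and CBS reduction as in step 11 gives the (R)-allylic alcohol F6. Pivaloylation (t-BuCOCl, pyridine, DMAP) gives the allylic pivalate F7. Lithium di(prop-1-en-2-yl)cuprate, LiCu(C3H5)2, made from 2-lithiopropene and CuBr·SMe2 in Et2O at −40 °C, should substitute anti at the unhindered C1 terminus through an allyl complex of trivalent copper, giving the isopropenyl silyl ether F8. Bu4NF then frees the alcohol F9, and Mitsunobu etherification with 18 as in step 9 gives 23.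

Step 10. Exchange of the bulky triisopropylsilyl group for palladium may be slow, so that the enol ether is recovered or merely hydrolysed. The fallback sets out from 19 and comes back at 20. Bu4NF buffered with AcOH (THF, 0 °C) frees the saturated ketone F10, and dehydrogenation with 2-iodoxybenzoic acid (DMSO, 70 °C) gives 20. The regiochemistry cannot go wrong, because C5 carries no hydrogen and only the C2–C3 bond can be desaturated.

Further compounds
F1 | step 4 | (5R)-3,4-dibromo-5-(l-menthyloxy)-4-methyldihydrofuran-2(3H)-one (C3 and C4 not defined) | C[C@@H]1CC[C@H]([C@@H](C1)O[C@@H]1OC(=O)C(Br)C1(C)Br)C(C)C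
F2 | step 4 | (5R)-3-bromo-5-(l-menthyloxy)-4-methylfuran-2(5H)-one | C[C@@H]1CC[C@H]([C@@H](C1)O[C@@H]1OC(=O)C(Br)=C1C)C(C)C
F3 | step 4 | 7a-bromo analogue of 10 (bromine in place of the C4 hydrogen, lower face) | C1C(O[Si](C(C)C)(C(C)C)C(C)C)=C[C@H](C)[C@]2(Br)C(=O)O[C@@H](O[C@@H]3C[C@H](C)CC[C@H]3C(C)C)[C@]12C
F4 | step 13 | tert-butyldimethylsilyl ether of 17 | C1C(O[Si](C(C)C)(C(C)C)C(C)C)=C[C@H](C)[C@H](CO[Si](C)(C)C(C)(C)C)[C@@]1(CCC(=O)OC)C
F5 | step 13 | enone: as 20 with CH2OSi(t-Bu)Me2 in place of CH2OAr | O=C1C=C(C)[C@H](CO[Si](C)(C)C(C)(C)C)[C@](C)(CCC(=O)OC)C1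
F6 | step 13 | (R)-allylic alcohol: as 21 with CH2OSi(t-Bu)Me2 in place of CH2OAr | O[C@H]1C=C(C)[C@H](CO[Si](C)(C)C(C)(C)C)[C@](C)(CCC(=O)OC)C1
F7 | step 13 | pivalate of F6 | CC(C)(C)C(=O)O[C@H]1C=C(C)[C@H](CO[Si](C)(C)C(C)(C)C)[C@](C)(CCC(=O)OC)C1
F8 | step 13 | isopropenyl silyl ether: as 23 with CH2OSi(t-Bu)Me2 in place of CH2OAr | C=C(C)[C@@H]1C=C(C)[C@H](CO[Si](C)(C)C(C)(C)C)[C@](C)(CCC(=O)OC)C1
F9 | step 13 | primary alcohol: as 23 with CH2OH in place of CH2OAr | C=C(C)[C@@H]1C=C(C)[C@H](CO)[C@](C)(CCC(=O)OC)C1
F10 | step 10 | saturated ketone: C1 ketone, C3 methyl on the upper face, C4 CH2OAr, C5 methyl and CH2CH2CO2Me | O=C1C[C@H](C)[C@H](COc2ccc3ccc(=O)oc3c2)[C@](C)(CCC(=O)OC)C1
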